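**Plan**
1. Retrosynthesis: the furanone is opened at C3–C4 (Dieckmann condensation) to the acyclic Z-enol propanoate 24 of a 2-oxo ester. Then the O1–C2 acyl bond (propanoic anhydride) and the C5–C1' bond (Grignard reagent plus dimethyl oxalate) are cut, then the C7'–C8' bond of the diene (alkenylalane plus alkenyl iodide), the furan–C13' bond (B-alkyl Suzuki–Miyaura coupling) and the C3'–C4' bond (copper-catalysed alkyl–alkyl coupling).
2. Enabling feature: ring atoms O1–C2(=O)–C3(CH3) are a propanoyl group on the enol oxygen of C5, and C4 is an ester-level carbon 1,5 to the acidic C3–H. The whole 4-hydroxy-3-methylfuranone with its 5-ylidene is therefore latent in a neutral enol ester.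
3. Forward order: the furan is bought as 3-bromofuran. West alkenyl iodide 10 (steps 1–5) and east alkynol 16 (steps 6–8) are joined at the diene (step 9). The chain end is turned into the keto ester and its enol propanoate (steps 10–12), and the furanone ring is closed last, so the tetronic acid never needs protection.
4. Stereochemistry: C10' (S) comes from an Evans allylation and C2' (R) from the chiral pool ((2S)-3-bromo-2-methylpropan-1-ol). The 6'E,8'E-diene comes from a syn-carboalumination and a Takai olefination joined with retention. The 5Z-ylidene comes from thermodynamically controlled enol ester formation and is carried unchanged through the ring closure.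
5. Numbering: furanone atoms are O1, C2 (lactone C=O), C3 (C–CH3), C4 (C–OH), C5; side-chain atoms C1'–C13' are counted from the ylidene carbon.

Key step: step 13

Remark: building blocks 1, 11 and 13 are taken as purchasable, and the target is handled as the 4-hydroxy (enol) tautomer shown.

**Step 1**
Reactants: 1 (4R)-4-benzyl-3-propanoyl-1,3-oxazolidin-2-one; 2 3-iodoprop-1-ene (allyl iodide)
Product: 4 (4R)-4-benzyl-3-[(2S)-2-methylpent-4-enoyl]-1,3-oxazolidin-2-one, via sodium enolate 3 (not isolated)
Conditions: NaN(SiMe3)2, THF, −78 °C; then allyl iodide, −78 to −45 °C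
Reagents that add atoms: none
Why: Evans asymmetric alkylation, in which the chelated sodium Z-enolate is allylated on the face opposite the benzyl group, sets the (S) centre that becomes C10'.

**Step 2**
Reactants: 4 (4R)-4-benzyl-3-[(2S)-2-methylpent-4-enoyl]-1,3-oxazolidin-2-one; 5 3-bromofuran
Product: 7 (4R)-4-benzyl-3-[(2S)-5-(furan-3-yl)-2-methylpentanoyl]-1,3-oxazolidin-2-one, via alkylborane 6 (not isolated)
Conditions: 9-BBN, THF, 0 °C to rt; then 3-bromofuran, PdCl2(dppf) (cat.), K3PO4, DMF, 50 °C
Reagents that add atoms: none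
Why: Anti-Markovnikov hydroboration of the terminal alkene followed by B-alkyl Suzuki–Miyaura coupling should join the primary alkylborane to C3 of the furan, the imide and its α-centre being inert to 9-BBN and to anhydrous phosphate.

**Step 3**
Reactants: 7 (4R)-4-benzyl-3-[(2S)-5-(furan-3-yl)-2-methylpentanoyl]-1,3-oxazolidin-2-one
Product: 8 (2S)-5-(furan-3-yl)-2-methylpentan-1-ol
Conditions: LiBH4, MeOH (1 equiv), Et2O, 0 °C
Reagents that add atoms: none
Why: Reductive cleavage of the N-acyl oxazolidinone by borohydride at the exocyclic carbonyl should give the primary alcohol without touching the stereocentre and return the auxiliary.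

**Step 4**
Reactants: 8 (2S)-5-(furan-3-yl)-2-methylpentan-1-ol
Product: 9 (2S)-5-(furan-3-yl)-2-methylpentanal
Conditions: Dess–Martin periodinane, CH2Cl2, 0 °C to rt
Reagents that add atoms: none
Why: Dess–Martin oxidation is close to neutral, so the α-methyl aldehyde should form without epimerisation and is used at once.

**Step 5**
Reactants: 9 (2S)-5-(furan-3-yl)-2-methylpentanal
Product: 10 3-[(4S,5E)-6-iodo-4-methylhex-5-en-1-yl]furan
Conditions: CrCl2, CHI3, THF/1,4-dioxane, 0 °C to rt
Reagents that add atoms: iodoform, IC(I)I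
Why: Takai olefination, in which the gem-dichromium species from CHI3 and CrCl2 adds to the aldehyde and eliminates to the E-alkenyl iodide under non-basic conditions, should keep the α-stereocentre intact.

**Step 6**
Reactants: 11 (2S)-3-bromo-2-methylpropan-1-ol
Product: 12 [(2S)-3-bromo-2-methylpropoxy](tert-butyl)dimethylsilane
Conditions: TBSCl, imidazole, CH2Cl2, 0 °C to rt
Reagents that add atoms: tert-butyldimethylsilyl chloride, CC(C)(C)[Si](C)(C)Cl
Why: Standard silylation of a primary alcohol protects the hydroxyl group against the Grignard reagent of the next step.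

**Step 7**
Reactants: 12 [(2S)-3-bromo-2-methylpropoxy](tert-butyl)dimethylsilane; 13 (4-bromobut-1-yn-1-yl)trimethylsilane
Product: 15 tert-butyl(dimethyl){[(2R)-2-methyl-7-(trimethylsilyl)hept-6-yn-1-yl]oxy}silane, via Grignard reagent 14 (not isolated)
Conditions: Mg, THF (13 to 14); then 12, Li2CuCl4 (cat.), NMP, THF, 0 °C to rt
Reagents that add atoms: none
Why: Copper-catalysed alkyl–alkyl coupling of a primary Grignard reagent with a primary bromide (Kochi-type coupling) forms C3'–C4' one carbon away from the stereocentre, which is untouched (the descriptor changes from S to R only through the priority change).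

**Step 8**
Reactants: 15 tert-butyl(dimethyl){[(2R)-2-methyl-7-(trimethylsilyl)hept-6-yn-1-yl]oxy}silane
Product: 16 (2R)-2-methylhept-6-yn-1-ol
Conditions: Bu4NF, THF, rt
Reagents that add atoms: none
Why: Fluoride-induced desilylation should cleave both the O–Si bond and the alkynyl C–Si bond in one operation.

**Step 9**
Reactants: 16 (2R)-2-methylhept-6-yn-1-ol; 10 3-[(4S,5E)-6-iodo-4-methylhex-5-en-1-yl]furan
Product: 18 (2R,6E,8E,10S)-13-(furan-3-yl)-2,6,10-trimethyltrideca-6,8-dien-1-ol, via alkenylalane 17 (not isolated)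
Conditions: AlMe3, Cp2ZrCl2 (cat.), CH2Cl2, 0 °C to rt; volatiles removed; then 10, ZnCl2 (co-catalyst), Pd(PPh3)4 (cat.), THF, rt
Reagents that add atoms: trimethylaluminium, C[Al](C)C
Why: Negishi zirconium-catalysed syn-carboalumination puts the methyl group on the internal and aluminium on the terminal alkyne carbon (E-alkenylalane), and cross-coupling with 10 on zerovalent palladium proceeds with retention at both sp2 carbons to give the E,E-diene.

**Step 10**
Reactants: 18 (2R,6E,8E,10S)-13-(furan-3-yl)-2,6,10-trimethyltrideca-6,8-dien-1-ol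
Product: 19 3-[(4S,5E,7E,12R)-13-bromo-4,8,12-trimethyltrideca-5,7-dien-1-yl]furan
Conditions: CBr4, PPh3, CH2Cl2, 0 °C
Reagents that add atoms: tetrabromomethane, BrC(Br)(Br)Br
Why: Appel bromination is an SN2 displacement at the primary carbon under neutral conditions that the furan and the diene should tolerate.

**Step 11**
Reactants: 19 3-[(4S,5E,7E,12R)-13-bromo-4,8,12-trimethyltrideca-5,7-dien-1-yl]furan; 20 dimethyl oxalate
Product: 22 methyl (4R,8E,10E,12S)-15-(furan-3-yl)-4,8,12-trimethyl-2-oxopentadeca-8,10-dienoate, via Grignard reagent 21 (not isolated)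
Conditions: Mg, THF, rt to 40 °C; then added to (CO2Me)2 (excess), THF, −78 °C; aqueous work-up
Reagents that add atoms: none
Why: Inverse addition of a Grignard reagent to excess dialkyl oxalate at low temperature stops at the tetrahedral adduct, which gives the 2-oxo ester on work-up (classical α-keto ester synthesis).

**Step 12**
Reactants: 22 methyl (4R,8E,10E,12S)-15-(furan-3-yl)-4,8,12-trimethyl-2-oxopentadeca-8,10-dienoate; 23 propanoic anhydride
Product: 24 methyl (2Z,4R,8E,10E,12S)-15-(furan-3-yl)-4,8,12-trimethyl-2-(propanoyloxy)pentadeca-2,8,10-trienoate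
Conditions: (EtCO)2O, Et3N, DMAP (cat.), CH2Cl2, 0 °C to rt
Reagents that add atoms: none
Why: DMAP-catalysed O-acylation of the keto ester enol (enol ester formation) can only involve C3, and the Z isomer, with the chain trans to the ester group, is expected to predominate as the more stable isomer, any E isomer being removed by chromatography.

**Step 13**
Reactants: 24 methyl (2Z,4R,8E,10E,12S)-15-(furan-3-yl)-4,8,12-trimethyl-2-(propanoyloxy)pentadeca-2,8,10-trienoate
Product: 26 (5Z)-5-[(2R,6E,8E,10S)-13-(furan-3-yl)-2,6,10-trimethyltrideca-6,8-dien-1-ylidene]-4-hydroxy-3-methylfuran-2(5H)-one, via lithium tetronate 25 (not isolated)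
Conditions: LiN(SiMe3)2 (3 equiv), THF, −78 to −20 °C; then 1 M HCl
Reagents that add atoms: none
Why: LiN(SiMe3)2 removes a proton from the propanoyl CH2 (the future C3), the ester enolate adds to the adjacent methyl ester carbonyl (the future C4), methoxide leaves, and the 2,4-dione is deprotonated at once to lithium tetronate 25, the thermodynamic sink that makes the Claisen step irreversible, before acid releases the 4-hydroxyfuranone. The closest known reaction type is the Dieckmann condensation of 2-(acyloxy) esters and 2-(acyloxy)acrylates, the standard ring closure to tetronic acids and pulvinones. The furanone ring closes in the 5-exo-trig mode at the ester carbonyl (enolendo with respect to the enolate), helped by the sp2 C5, which holds O1 and C4 in one plane. No stereocentre is formed; the Z geometry at C5=C1' is inherited from 24 because that double bond is not touched, and C2' and C10' lie outside the reacting array. The step needs deprotonation at the acyl CH2 and not at the tertiary allylic C4–H of 24 (the future C2'–H), whose removal would scramble that centre: the acyl protons are more acidic and more accessible, and allylic 1,3-strain with the acyloxy group holds the C4–H bond in the plane of the alkene, out of overlap with the π system. It also needs cyclisation to outrun loss of the acyl group as methylketene or by attack of methoxide, which the low temperature, the excess of hindered amide base and the five-membered transition state are expected to secure.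

**Compound list**
1 | (4R)-4-benzyl-3-propanoyl-1,3-oxazolidin-2-one | CCC(=O)N1[C@H](Cc2ccccc2)COC1=O | starting material
2 | 3-iodoprop-1-ene (allyl iodide) | C=CCI | starting material
3 | sodium (Z)-enolate of 1 | C/C=C(\[O-])N1[C@H](Cc2ccccc2)COC1=O.[Na+] | intermediate (not isolated)
4 | (4R)-4-benzyl-3-[(2S)-2-methylpent-4-enoyl]-1,3-oxazolidin-2-one | O=C(N1[C@H](Cc2ccccc2)COC1=O)[C@@H](C)CC=C | intermediate
5 | 3-bromofuran | Brc1ccoc1 | starting material
6 | (4R)-4-benzyl-3-[(2S)-5-(9-borabicyclo[3.3.1]nonan-9-yl)-2-methylpentanoyl]-1,3-oxazolidin-2-one | O=C(N1[C@H](Cc2ccccc2)COC1=O)[C@@H](C)CCCB1C2CCCC1CCC2 | intermediate (not isolated)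
7 | (4R)-4-benzyl-3-[(2S)-5-(furan-3-yl)-2-methylpentanoyl]-1,3-oxazolidin-2-one | O=C(N1[C@H](Cc2ccccc2)COC1=O)[C@@H](C)CCCc1ccoc1 | intermediate
8 | (2S)-5-(furan-3-yl)-2-methylpentan-1-ol | OC[C@@H](C)CCCc1ccoc1 | intermediate
9 | (2S)-5-(furan-3-yl)-2-methylpentanal | O=C[C@@H](C)CCCc1ccoc1 | intermediate
10 | 3-[(4S,5E)-6-iodo-4-methylhex-5-en-1-yl]furan | I/C=C/[C@@H](C)CCCc1ccoc1 | intermediate
11 | (2S)-3-bromo-2-methylpropan-1-ol | OC[C@H](C)CBr | starting material
12 | [(2S)-3-bromo-2-methylpropoxy](tert-butyl)dimethylsilane | CC(C)(C)[Si](C)(C)OC[C@H](C)CBr | intermediate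
13 | (4-bromobut-1-yn-1-yl)trimethylsilane | C[Si](C)(C)C#CCCBr | starting material
14 | [4-(trimethylsilyl)but-3-yn-1-yl]magnesium bromide | C[Si](C)(C)C#CCC[Mg]Br | intermediate (not isolated)
15 | tert-butyl(dimethyl){[(2R)-2-methyl-7-(trimethylsilyl)hept-6-yn-1-yl]oxy}silane | CC(C)(C)[Si](C)(C)OC[C@H](C)CCCC#C[Si](C)(C)C | intermediate
16 | (2R)-2-methylhept-6-yn-1-ol | OC[C@H](C)CCCC#C | intermediate
17 | {(1E,6R)-7-[(dimethylalumanyl)oxy]-2,6-dimethylhept-1-en-1-yl}dimethylalumane | C[Al](C)OC[C@H](C)CCC/C(C)=C/[Al](C)C | intermediate (not isolated)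
18 | (2R,6E,8E,10S)-13-(furan-3-yl)-2,6,10-trimethyltrideca-6,8-dien-1-ol | OC[C@H](C)CCC/C(C)=C/C=C/[C@@H](C)CCCc1ccoc1 | intermediate
19 | 3-[(4S,5E,7E,12R)-13-bromo-4,8,12-trimethyltrideca-5,7-dien-1-yl]furan | BrC[C@H](C)CCC/C(C)=C/C=C/[C@@H](C)CCCc1ccoc1 | intermediate
20 | dimethyl oxalate | COC(=O)C(=O)OC | starting material
21 | [(2R,6E,8E,10S)-13-(furan-3-yl)-2,6,10-trimethyltrideca-6,8-dien-1-yl]magnesium bromide | Br[Mg]C[C@H](C)CCC/C(C)=C/C=C/[C@@H](C)CCCc1ccoc1 | intermediate (not isolated)
22 | methyl (4R,8E,10E,12S)-15-(furan-3-yl)-4,8,12-trimethyl-2-oxopentadeca-8,10-dienoate | COC(=O)C(=O)C[C@H](C)CCC/C(C)=C/C=C/[C@@H](C)CCCc1ccoc1 | intermediate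
23 | propanoic anhydride | CCC(=O)OC(=O)CC | starting material
24 | methyl (2Z,4R,8E,10E,12S)-15-(furan-3-yl)-4,8,12-trimethyl-2-(propanoyloxy)pentadeca-2,8,10-trienoate | COC(=O)/C(OC(=O)CC)=C/[C@H](C)CCC/C(C)=C/C=C/[C@@H](C)CCCc1ccoc1 | intermediate
25 | lithium 4-olate (lithium tetronate) of 26 | CC1=C([O-])/C(=C/[C@H](C)CCC/C(C)=C/C=C/[C@@H](C)CCCc2ccoc2)OC1=O.[Li+] | intermediate (not isolated)
26 | (5Z)-5-[(2R,6E,8E,10S)-13-(furan-3-yl)-2,6,10-trimethyltrideca-6,8-dien-1-ylidene]-4-hydroxy-3-methylfuran-2(5H)-one | CC1=C(O)/C(=C/[C@H](C)CCC/C(C)=C/C=C/[C@@H](C)CCCc2ccoc2)OC1=O | target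

**Step count and risks**
Total step count: 13. Longest linear sequence: 10 steps (steps 1–5, then 9–13).

Steps most likely to fail:

1. Step 13. The enolate may form at the wrong site (the allylic C4–H of 24, with loss of configuration), or the acyl enolate may fragment to methylketene and the keto ester enolate before it cyclises. The fallback sets out from dienol 18 and comes back to the route at target 26. Compound 18 is oxidised with Dess–Martin periodinane to (2R,6E,8E,10S)-13-(furan-3-yl)-2,6,10-trimethyltrideca-6,8-dienal F1. The known 4-methoxy-3-methylfuran-2(5H)-one is lithiated at C5 with LiN(iPr)2 (THF, −78 °C) to 5-lithio-4-methoxy-3-methylfuran-2(5H)-one F2. This should add to F1 to give the aldol adduct 5-[(2R,6E,8E,10S)-13-(furan-3-yl)-1-hydroxy-2,6,10-trimethyltrideca-6,8-dien-1-yl]-4-methoxy-3-methylfuran-2(5H)-one F3 as a mixture of epimers. MsCl and Et3N convert it into its methanesulfonate F4, which DBU should eliminate through the C5 carbanion, from either epimer, to the (5Z)-ylidene methyl tetronate F5. LiSPr in HMPA then removes the O-methyl group to give 26.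

2. Step 9. Methyl transfer from aluminium or zinc to palladium (methylation of the alkenyl iodide) and sluggish transmetalation of the alkoxide-bearing alane may erode the one-pot coupling. The fallback sets out from alkynol 16 and aldehyde 9 and comes back at dienol 18. Compound 16 is carboaluminated as before (via 17) and the alane is quenched with I2 to (2R,6E)-7-iodo-2,6-dimethylhept-6-en-1-ol F6. Aldehyde 9 is homologated with the Ohira–Bestmann reagent (K2CO3, MeOH, 0 °C) to 3-[(4S)-4-methylhex-5-yn-1-yl]furan F7. F7 is hydroborated with pinacolborane (Cp2Zr(H)Cl cat.) to 2-[(1E,3S)-6-(furan-3-yl)-3-methylhex-1-en-1-yl]-4,4,5,5-tetramethyl-1,3,2-dioxaborolane F8. Suzuki–Miyaura coupling of F6 with F8 (Pd(PPh3)4, aqueous NaOH, THF) should give 18 from two geometrically defined, purified partners.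

3. Step 2. The phosphate base may cleave the N-acyl oxazolidinone, or transmetalation of the alkylborane may be slow beside the imide. The fallback sets out from imide 4 and comes back at alcohol 8. LiBH4 reduction of 4 gives (2S)-2-methylpent-4-en-1-ol F9, which is silylated (TBSCl, imidazole) to tert-butyl(dimethyl){[(2S)-2-methylpent-4-en-1-yl]oxy}silane F10. Hydroboration with 9-BBN gives the alkylborane 9-[(4S)-5-{[tert-butyl(dimethyl)silyl]oxy}-4-methylpentyl]-9-borabicyclo[3.3.1]nonane F11. This is coupled with 3-bromofuran 5 (PdCl2(dppf), K3PO4, DMF) to tert-butyl{[(2S)-5-(furan-3-yl)-2-methylpentyl]oxy}dimethylsilane F12, and Bu4NF then gives 8.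

**Further compounds**
F1 | step 13 | (2R,6E,8E,10S)-13-(furan-3-yl)-2,6,10-trimethyltrideca-6,8-dienal | O=C[C@H](C)CCC/C(C)=C/C=C/[C@@H](C)CCCc1ccoc1
F2 | step 13 | 5-lithio-4-methoxy-3-methylfuran-2(5H)-one | [Li]C1OC(=O)C(C)=C1OC
F3 | step 13 | 5-[(2R,6E,8E,10S)-13-(furan-3-yl)-1-hydroxy-2,6,10-trimethyltrideca-6,8-dien-1-yl]-4-methoxy-3-methylfuran-2(5H)-one (mixture of epimers at C5 and C1') | COC1=C(C)C(=O)OC1C(O)[C@H](C)CCC/C(C)=C/C=C/[C@@H](C)CCCc2ccoc2
F4 | step 13 | methanesulfonate of F3 | COC1=C(C)C(=O)OC1C(OS(C)(=O)=O)[C@H](C)CCC/C(C)=C/C=C/[C@@H](C)CCCc2ccoc2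
F5 | step 13 | (5Z)-5-[(2R,6E,8E,10S)-13-(furan-3-yl)-2,6,10-trimethyltrideca-6,8-dien-1-ylidene]-4-methoxy-3-methylfuran-2(5H)-one | COC1=C(C)C(=O)O/C1=C\[C@H](C)CCC/C(C)=C/C=C/[C@@H](C)CCCc2ccoc2
F6 | step 9 | (2R,6E)-7-iodo-2,6-dimethylhept-6-en-1-ol | OC[C@H](C)CCC/C(C)=C/I
F7 | step 9 | 3-[(4S)-4-methylhex-5-yn-1-yl]furan | C#C[C@@H](C)CCCc1ccoc1
F8 | step 9 | 2-[(1E,3S)-6-(furan-3-yl)-3-methylhex-1-en-1-yl]-4,4,5,5-tetramethyl-1,3,2-dioxaborolane | CC1(C)OB(/C=C/[C@@H](C)CCCc2ccoc2)OC1(C)C
F9 | step 2 | (2S)-2-methylpent-4-en-1-ol | OC[C@@H](C)CC=C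
F10 | step 2 | tert-butyl(dimethyl){[(2S)-2-methylpent-4-en-1-yl]oxy}silane | CC(C)(C)[Si](C)(C)OC[C@@H](C)CC=C
F11 | step 2 | 9-[(4S)-5-{[tert-butyl(dimethyl)silyl]oxy}-4-methylpentyl]-9-borabicyclo[3.3.1]nonane | CC(C)(C)[Si](C)(C)OC[C@@H](C)CCCB1C2CCCC1CCC2
F12 | step 2 | tert-butyl{[(2S)-5-(furan-3-yl)-2-methylpentyl]oxy}dimethylsilane | CC(C)(C)[Si](C)(C)OC[C@@H](C)CCCc1ccoc1
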